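**Plan**
- Retrosynthesis: the lactone O–C6 bond is cut first (iodolactonisation of the C12 carboxylate onto a ring alkene), then C5=C6 (ring-closing metathesis), C1–C2 (Nozaki–Hiyama–Kishi coupling) and the C8 tiglate; this leads to lactone fragment 13 and aldehyde fragment 20.
- Enabling feature: in the ten-membered carbocycle (C1–C10) the C12 carboxyl hangs from C7 through C11 and lies γ,δ to a (Z)-C5=C6 bond, so 5-exo capture of an iodonium ion closes the ring O–C12–C11–C7–C6. A temporary 8,12-lactone (O–C8–C7–C11–C12) carries the trans C7/C8 relationship and is opened in the same flask; the iodine at C5 is removed one step later.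
- Forward order of rings: butenolide (metathesis) → trans-disubstituted α-methylene lactone → coupling and epoxide → ten-membered ring (metathesis) → 6,12-γ-lactone (key step) → tiglate and C15 aldehyde.
- Stereochemistry: C8 from (S)-epichlorohydrin; C7 by anti cuprate addition; C4 by Ir-catalysed allylic alkylation; C2 by CBS reduction; C1/C10 by hydroxyl-directed epoxidation; C6 in the key step under control of C7.

Key step: step 19

Remark: germacrane numbering is used (C1–C10 ring; C6 lactone carbinol; C7 bears C11(=C13H2)–C12O; C8 tiglate carbon; C14 methyl on C10; C15 on C4; α = below, β = above, H-7 α). The target is taken as the open 2-hydroxy-15-aldehyde as drawn.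

**Route**

Step 1
Reactants: 1 (S)-epichlorohydrin
Product: 2 (S)-1-chloro-5-(trimethylsilyl)pent-4-yn-2-ol
Conditions: trimethylsilylacetylene, n-BuLi, THF, −78 °C; BF3·OEt2; then 1, −78 °C; NH4Cl (aq)
Reagents that add atoms: trimethylsilylacetylene C#C[Si](C)(C)C
Why: BF3-promoted alkynylation of the terminal epoxide takes place at the unsubstituted ring carbon, so the stereocentre of 1 (later C8) is not touched.

Step 2
Reactants: 2 (S)-1-chloro-5-(trimethylsilyl)pent-4-yn-2-ol
Product: 5 (S)-hex-1-en-5-yn-3-ol, via silyl epoxide 3 (not isolated), via silyl enynol 4 (not isolated)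
Conditions: Me3SI (4 equiv), n-BuLi (3.9 equiv), THF, −10 °C to rt; then K2CO3, MeOH, rt
Reagents that add atoms: trimethylsulfonium iodide C[S+](C)C.[I-]
Why: the alkoxide closes to epoxide 3, dimethylsulfonium methylide opens its CH2 terminus and the betaine loses Me2S to give the allylic alcohol (sulfonium-ylide one-carbon homologation of an epoxide), and K2CO3/MeOH then protodesilylates the alkyne, all without touching the stereocentre.

Step 3
Reactants: 5 (S)-hex-1-en-5-yn-3-ol
Product: 7 (S,E)-6-iodo-5-methylhexa-1,5-dien-3-ol, via alkenylalane 6 (not isolated)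
Conditions: AlMe3 (3 equiv), Cp2ZrCl2 (25 mol %), CH2Cl2, 0 °C to rt; then I2, THF, −30 to 0 °C
Reagents that add atoms: trimethylaluminium C[Al](C)C; iodine II
Why: Zr-catalysed syn carboalumination (Negishi) puts CH3 on the internal and Al on the terminal alkyne carbon, and iodinolysis with retention gives the (E)-iodoalkene that fixes the later C1=C10 geometry.

Step 4
Reactants: 7 (S,E)-6-iodo-5-methylhexa-1,5-dien-3-ol
Product: 8 (S,E)-6-iodo-5-methylhexa-1,5-dien-3-yl prop-2-enoate
Conditions: acryloyl chloride, Et3N, DMAP (cat.), CH2Cl2, −20 to 0 °C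
Reagents that add atoms: acryloyl chloride C=CC(=O)Cl
Why: plain O-acylation of a secondary alcohol sets up the diene for butenolide formation.

Step 5
Reactants: 8 (S,E)-6-iodo-5-methylhexa-1,5-dien-3-yl prop-2-enoate
Product: 9 (S)-5-[(E)-3-iodo-2-methylprop-2-en-1-yl]furan-2(5H)-one
Conditions: second-generation Grubbs catalyst (5 mol %), CH2Cl2 (0.01 M), 40 °C
Reagents that add atoms: none
Why: ring-closing metathesis of an allyl acrylate gives the five-membered butenolide with loss of ethylene, the trisubstituted iodoalkene being inert to the ruthenium carbene.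

Step 6
Reactants: 9 (S)-5-[(E)-3-iodo-2-methylprop-2-en-1-yl]furan-2(5H)-one
Product: 11 (4R,5S)-3-[(dimethylamino)methyl]-4-ethenyl-5-[(E)-3-iodo-2-methylprop-2-en-1-yl]oxolan-2-one, via magnesium enolate 10 (not isolated)
Conditions: CH2=CHMgBr (2.2 equiv), CuBr·SMe2 (1.1 equiv), THF, −78 °C; then CH2=NMe2+ I−, −78 °C to rt
Reagents that add atoms: vinylmagnesium bromide C=C[Mg]Br; N,N-dimethylmethyleneiminium iodide C=[N+](C)C.[I-]
Why: the vinyl cuprate adds 1,4 to the butenolide anti to the C8 substituent, which sets C7 trans to C8, and enolate 10 is trapped by the iminium salt (tandem conjugate addition–Mannich reaction); the new C11 centre is removed in step 7.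

Step 7
Reactants: 11 (4R,5S)-3-[(dimethylamino)methyl]-4-ethenyl-5-[(E)-3-iodo-2-methylprop-2-en-1-yl]oxolan-2-one
Product: 13 (4R,5S)-4-ethenyl-5-[(E)-3-iodo-2-methylprop-2-en-1-yl]-3-methylideneoxolan-2-one, via ammonium iodide 12 (not isolated)
Conditions: MeI, MeOH, rt; then NaHCO3 (aq), CH2Cl2, rt
Reagents that add atoms: none
Why: N-methylation followed by base-induced β-elimination of trimethylamine unveils the exocyclic C11=C13 methylene.

Step 8
Reactants: 14 (E)-but-2-ene-1,4-diol
Product: 15 (E)-4-[(4-methoxybenzyl)oxy]but-2-en-1-ol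
Conditions: NaH (1 equiv), THF, 0 °C; 4-methoxybenzyl chloride, Bu4NI (cat.), rt (diol in excess)
Reagents that add atoms: 4-methoxybenzyl chloride COc1ccc(CCl)cc1
Why: Williamson mono-etherification of the symmetric diol gives the PMB ether that later becomes C15–O.

Step 9
Reactants: 15 (E)-4-[(4-methoxybenzyl)oxy]but-2-en-1-ol
Product: 16 (E)-4-[(4-methoxybenzyl)oxy]but-2-en-1-yl methyl carbonate
Conditions: ClCO2Me, pyridine, CH2Cl2, 0 °C
Reagents that add atoms: methyl chloroformate COC(=O)Cl
Why: carbonate formation supplies the leaving group, and the internal methoxide base, for the allylic substitution.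

Step 10
Reactants: 16 (E)-4-[(4-methoxybenzyl)oxy]but-2-en-1-yl methyl carbonate; 17 dimethyl malonate
Product: 18 dimethyl 2-[(R)-1-[(4-methoxybenzyl)oxy]but-3-en-2-yl]propanedioate
Conditions: [Ir(cod)Cl]2 (2 mol %), binaphthol-derived bis(1-phenylethyl)phosphoramidite ligand (4 mol %; the enantiomer that delivers (R)-18), TBD (8 mol %), THF, 50 °C
Reagents that add atoms: none
Why: Ir-catalysed asymmetric allylic alkylation attacks the substituted allyl terminus and gives the branched product, the chiral ligand setting the stereocentre that becomes C4.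

Step 11
Reactants: 18 dimethyl 2-[(R)-1-[(4-methoxybenzyl)oxy]but-3-en-2-yl]propanedioate
Product: 19 methyl (S)-3-{[(4-methoxybenzyl)oxy]methyl}pent-4-enoate
Conditions: LiCl, H2O, DMSO, 150 °C
Reagents that add atoms: none
Why: Krapcho dealkoxycarbonylation removes one ester without touching the stereocentre (the descriptor changes only through CIP priorities).

Step 12
Reactants: 19 methyl (S)-3-{[(4-methoxybenzyl)oxy]methyl}pent-4-enoate
Product: 20 (S)-3-{[(4-methoxybenzyl)oxy]methyl}pent-4-enal
Conditions: iBu2AlH (1.05 equiv), CH2Cl2, −78 °C; Rochelle salt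
Reagents that add atoms: none
Why: partial reduction of the ester stops at the aldehyde because the tetrahedral aluminate is stable at low temperature.

Step 13
Reactants: 13 (4R,5S)-4-ethenyl-5-[(E)-3-iodo-2-methylprop-2-en-1-yl]-3-methylideneoxolan-2-one; 20 (S)-3-{[(4-methoxybenzyl)oxy]methyl}pent-4-enal
Product: 21 (4R,5S)-4-ethenyl-5-[(2E,4RS,6S)-4-hydroxy-6-{[(4-methoxybenzyl)oxy]methyl}-2-methylocta-2,7-dien-1-yl]-3-methylideneoxolan-2-one (both C2 epimers)
Conditions: CrCl2 (4 equiv), NiCl2 (2 mol %), DMSO, rt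
Reagents that add atoms: none
Why: the Nozaki–Hiyama–Kishi coupling adds the alkenylchromium species chemoselectively to the aldehyde with retention of the E geometry and tolerates the lactone and acrylate; C2 is not controlled here and is corrected in steps 14 and 15.

Step 14
Reactants: 21 allylic alcohol (both C2 epimers)
Product: 22 (4R,5S)-4-ethenyl-5-[(2E,6S)-6-{[(4-methoxybenzyl)oxy]methyl}-2-methyl-4-oxoocta-2,7-dien-1-yl]-3-methylideneoxolan-2-one
Conditions: Dess–Martin periodinane, NaHCO3, CH2Cl2, 0 °C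
Reagents that add atoms: none
Why: oxidation under non-basic conditions converges both epimers to the enone and avoids vinylogous β-elimination of the C8 lactone oxygen.

Step 15
Reactants: 22 enone
Product: 23 (4R,5S)-4-ethenyl-5-[(2E,4S,6S)-4-hydroxy-6-{[(4-methoxybenzyl)oxy]methyl}-2-methylocta-2,7-dien-1-yl]-3-methylideneoxolan-2-one
Conditions: (R)-Me-CBS oxazaborolidine (20 mol %), catecholborane, toluene, −78 °C
Reagents that add atoms: none
Why: in the CBS reduction the alkenyl group acts as the large substituent, so the (R)-catalyst should deliver hydride to give the (2S)-allylic alcohol, while lactone and terminal alkenes are untouched by catecholborane at this temperature.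

Step 16
Reactants: 23 (2S)-allylic alcohol
Product: 24 (4R,5S)-4-ethenyl-5-{[(2R,3R)-3-[(1S,3S)-1-hydroxy-3-{[(4-methoxybenzyl)oxy]methyl}pent-4-en-1-yl]-2-methyloxiran-2-yl]methyl}-3-methylideneoxolan-2-one
Conditions: mCPBA (1.1 equiv), NaHCO3, CH2Cl2, 0 °C
Reagents that add atoms: 3-chloroperoxybenzoic acid OOC(=O)c1cccc(Cl)c1
Why: in this hydroxyl-directed peracid epoxidation, A1,3 strain with the C14 methyl puts H2 in the alkene plane, so oxygen is delivered syn to the hydroxyl (threo) and sets C1 and C10; the trisubstituted alkene is far more reactive than the vinyl groups and the acrylate.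

Step 17
Reactants: 24 epoxy alcohol
Product: 25 triethylsilyl ether of 24 (C2–OSiEt3)
Conditions: Et3SiCl, imidazole, DMF, 0 °C
Reagents that add atoms: chlorotriethylsilane CC[Si](Cl)(CC)CC
Why: silylation blocks the C2 hydroxyl, which could otherwise capture the iodonium ion in step 19 or form a lactol or lactone with C15 in step 23.

Step 18
Reactants: 25 triethylsilyl ether
Product: 26 (5Z)-1β,10α-epoxy-15-[(4-methoxybenzyl)oxy]-2α-(triethylsilyloxy)-4αH-germacra-5,11(13)-dien-12,8α-olide
Conditions: second-generation Hoveyda–Grubbs catalyst (10 mol %), 1,4-benzoquinone (20 mol %), toluene (1 mM), 80 °C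
Reagents that add atoms: none
Why: ring-closing metathesis of the two monosubstituted alkenes closes the ten-membered carbocycle, the Z olefin being expected as the less strained geometry; prior epoxidation has removed the trisubstituted alkene that would give cyclopentenes, and the 1,1-disubstituted acrylate is much less reactive.

Step 19
Reactants: 26 (5Z)-8,12-lactone
Product: 28 1β,10α-epoxy-8α-hydroxy-5β-iodo-15-[(4-methoxybenzyl)oxy]-2α-(triethylsilyloxy)-4αH-germacr-11(13)-en-12,6α-olide, via lithium hydroxy carboxylate 27 (not isolated)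
Conditions: LiOH·H2O (1.5 equiv), THF/H2O, 0 °C; then NaHCO3, I2 (3 equiv), MeCN/H2O, 0 °C, dark; Na2S2O3
Reagents that add atoms: lithium hydroxide [Li+].[OH-]; iodine II
Why: LiOH opens the temporary 8,12-lactone to carboxylate 27, I2 forms an iodonium ion reversibly on the only electron-rich alkene, (Z)-C5=C6, and the C12 carboxylate oxygen attacks C6 anti to iodine, forming the O–C6 bond (iodolactonisation of a γ,δ-unsaturated acid, here a 2-methylene-4-pentenoic acid unit). The γ-lactone closes in a 5-exo mode on the iodonium ion, the 6-endo attack at C5 being slower. C6 is controlled by C7 through A1,3 strain: in the Z alkene H7 must lie in the alkene plane, so C8 and C11 point to opposite faces and the tether can deliver oxygen only to the face that gives the trans-fused lactone (6α-O, H6β, H7α); the C5 centre (iodine β) follows from anti addition and is erased in step 20. The step needs 5-exo regioselectivity and attack by the carboxylate and not by a hydroxyl or the epoxide oxygen: the anionic carboxylate under NaHCO3 is the best nucleophile, the C2 hydroxyl is silylated, the C8 hydroxyl could reach only C5 in a slower 5-endo mode, and the acrylate and PMB groups do not react with I2. The same operation moves the lactone from C8 to C6 and frees the C8 hydroxyl for the tiglate.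

Step 20
Reactants: 28 iodolactone
Product: 29 1β,10α-epoxy-8α-hydroxy-15-[(4-methoxybenzyl)oxy]-2α-(triethylsilyloxy)-4αH-germacr-11(13)-en-12,6α-olide
Conditions: Bu3SnH (2 equiv), Et3B (cat.), air, toluene (5 mM), 0 °C
Reagents that add atoms: none
Why: radical-chain dehalogenation removes the helper iodine, since iodine abstraction and hydrogen transfer are fast, high dilution disfavours intermolecular addition to the α-methylene lactone, and the C5 radical has only 4-exo or 5-endo paths to C11=C13.

Step 21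
Reactants: 29 8α-hydroxy lactone
Product: 30 1β,10α-epoxy-15-[(4-methoxybenzyl)oxy]-8α-(tigloyloxy)-2α-(triethylsilyloxy)-4αH-germacr-11(13)-en-12,6α-olide
Conditions: tiglic acid, 2,4,6-trichlorobenzoyl chloride, Et3N, toluene, rt; then 29, DMAP, rt
Reagents that add atoms: tiglic acid C/C=C(\C)C(=O)O
Why: Yamaguchi esterification acylates the hindered 8α-hydroxyl through the mixed anhydride and DMAP, avoids the vinylketene path that deconjugates enoyl chlorides, and keeps the E geometry.

Step 22
Reactants: 30 tiglate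
Product: 31 1β,10α-epoxy-15-hydroxy-8α-(tigloyloxy)-2α-(triethylsilyloxy)-4αH-germacr-11(13)-en-12,6α-olide
Conditions: DDQ, CH2Cl2/pH 7 buffer, 0 °C to rt
Reagents that add atoms: none
Why: oxidative cleavage of the PMB ether by DDQ frees the C15 hydroxyl while the silyl ether, epoxide and both enoates are inert.

Step 23
Reactants: 31 primary alcohol
Product: 32 1β,10α-epoxy-15-oxo-8α-(tigloyloxy)-2α-(triethylsilyloxy)-4αH-germacr-11(13)-en-12,6α-olide
Conditions: Dess–Martin periodinane, NaHCO3, CH2Cl2, 0 °C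
Reagents that add atoms: none
Why: buffered periodinane oxidation gives the aldehyde without epimerising C4, and the silyl group on O2 prevents lactol formation and over-oxidation.

Step 24
Reactants: 32 silyl-protected aldehyde
Product: 33 target, 1β,10α-epoxy-2α-hydroxy-15-oxo-8α-(tigloyloxy)-4αH-germacr-11(13)-en-12,6α-olide
Conditions: HF·pyridine, pyridine, THF, 0 °C
Reagents that add atoms: none
Why: buffered fluoride desilylation frees the C2 hydroxyl under conditions that should leave the epoxide, the α-methylene lactone, the tiglate and the C4 centre unchanged.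

**Compound list**
1 | (S)-epichlorohydrin, (S)-2-(chloromethyl)oxirane | ClC[C@@H]1CO1 | starting material
2 | (S)-1-chloro-5-(trimethylsilyl)pent-4-yn-2-ol | ClC[C@@H](O)CC#C[Si](C)(C)C | intermediate
3 | (S)-trimethyl[3-(oxiran-2-yl)prop-1-yn-1-yl]silane (not isolated) | C[Si](C)(C)C#CC[C@H]1CO1 | intermediate
4 | (S)-6-(trimethylsilyl)hex-1-en-5-yn-3-ol (not isolated) | C=C[C@@H](O)CC#C[Si](C)(C)C | intermediate
5 | (S)-hex-1-en-5-yn-3-ol | C=C[C@@H](O)CC#C | intermediate
6 | dimethylaluminium alkoxide of (S,E)-6-(dimethylalumanyl)-5-methylhexa-1,5-dien-3-ol (not isolated) | C=C[C@@H](O[Al](C)C)C/C(C)=C/[Al](C)C | intermediate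
7 | (S,E)-6-iodo-5-methylhexa-1,5-dien-3-ol | C=C[C@@H](O)C/C(C)=C/I | intermediate
8 | (S,E)-6-iodo-5-methylhexa-1,5-dien-3-yl prop-2-enoate | C=CC(=O)O[C@H](C=C)C/C(C)=C/I | intermediate
9 | (S)-5-[(E)-3-iodo-2-methylprop-2-en-1-yl]furan-2(5H)-one | O=C1C=C[C@H](C/C(C)=C/I)O1 | intermediate
10 | bromomagnesium enolate of (4S,5S)-4-ethenyl-5-[(E)-3-iodo-2-methylprop-2-en-1-yl]oxolan-2-one (not isolated) | Br[Mg]OC1=C[C@@H](C=C)[C@H](C/C(C)=C/I)O1 | intermediate
11 | (4R,5S)-3-[(dimethylamino)methyl]-4-ethenyl-5-[(E)-3-iodo-2-methylprop-2-en-1-yl]oxolan-2-one (C3 epimers, mainly 3,4-trans) | CN(C)CC1C(=O)O[C@@H](C/C(C)=C/I)[C@@H]1C=C | intermediate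
12 | trimethylammonium iodide of 11 (not isolated) | C[N+](C)(C)CC1C(=O)O[C@@H](C/C(C)=C/I)[C@@H]1C=C.[I-] | intermediate
13 | (4R,5S)-4-ethenyl-5-[(E)-3-iodo-2-methylprop-2-en-1-yl]-3-methylideneoxolan-2-one | C=C1C(=O)O[C@@H](C/C(C)=C/I)[C@@H]1C=C | intermediate
14 | (E)-but-2-ene-1,4-diol | OC/C=C/CO | starting material
15 | (E)-4-[(4-methoxybenzyl)oxy]but-2-en-1-ol | OC/C=C/COCc1ccc(OC)cc1 | intermediate
16 | (E)-4-[(4-methoxybenzyl)oxy]but-2-en-1-yl methyl carbonate | COC(=O)OC/C=C/COCc1ccc(OC)cc1 | intermediate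
17 | dimethyl malonate | COC(=O)CC(=O)OC | starting material
18 | dimethyl 2-[(R)-1-[(4-methoxybenzyl)oxy]but-3-en-2-yl]propanedioate | COC(=O)C(C(=O)OC)[C@H](COCc1ccc(OC)cc1)C=C | intermediate
19 | methyl (S)-3-{[(4-methoxybenzyl)oxy]methyl}pent-4-enoate | COC(=O)C[C@H](COCc1ccc(OC)cc1)C=C | intermediate
20 | (S)-3-{[(4-methoxybenzyl)oxy]methyl}pent-4-enal | O=CC[C@H](COCc1ccc(OC)cc1)C=C | intermediate
21 | (4R,5S)-4-ethenyl-5-[(2E,4RS,6S)-4-hydroxy-6-{[(4-methoxybenzyl)oxy]methyl}-2-methylocta-2,7-dien-1-yl]-3-methylideneoxolan-2-one | C=C1C(=O)O[C@@H](C/C(C)=C/C(O)C[C@H](COCc2ccc(OC)cc2)C=C)[C@@H]1C=C | intermediate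
22 | (4R,5S)-4-ethenyl-5-[(2E,6S)-6-{[(4-methoxybenzyl)oxy]methyl}-2-methyl-4-oxoocta-2,7-dien-1-yl]-3-methylideneoxolan-2-one | C=C1C(=O)O[C@@H](C/C(C)=C/C(=O)C[C@H](COCc2ccc(OC)cc2)C=C)[C@@H]1C=C | intermediate
23 | (4R,5S)-4-ethenyl-5-[(2E,4S,6S)-4-hydroxy-6-{[(4-methoxybenzyl)oxy]methyl}-2-methylocta-2,7-dien-1-yl]-3-methylideneoxolan-2-one | C=C1C(=O)O[C@@H](C/C(C)=C/[C@@H](O)C[C@H](COCc2ccc(OC)cc2)C=C)[C@@H]1C=C | intermediate
24 | (4R,5S)-4-ethenyl-5-{[(2R,3R)-3-[(1S,3S)-1-hydroxy-3-{[(4-methoxybenzyl)oxy]methyl}pent-4-en-1-yl]-2-methyloxiran-2-yl]methyl}-3-methylideneoxolan-2-one | C=C1C(=O)O[C@@H](C[C@@]2(C)O[C@@H]2[C@@H](O)C[C@H](COCc3ccc(OC)cc3)C=C)[C@@H]1C=C | intermediate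
25 | triethylsilyl ether of 24 at the carbinol oxygen (O2) | C=C1C(=O)O[C@@H](C[C@@]2(C)O[C@@H]2[C@@H](O[Si](CC)(CC)CC)C[C@H](COCc3ccc(OC)cc3)C=C)[C@@H]1C=C | intermediate
26 | (5Z)-1β,10α-epoxy-15-[(4-methoxybenzyl)oxy]-2α-(triethylsilyloxy)-4αH-germacra-5,11(13)-dien-12,8α-olide | C=C1C(=O)O[C@H]2C[C@@]3(C)O[C@@H]3[C@@H](O[Si](CC)(CC)CC)C[C@H](COCc4ccc(OC)cc4)/C=C\[C@H]12 | intermediate
27 | lithium (5Z)-1β,10α-epoxy-8α-hydroxy-15-[(4-methoxybenzyl)oxy]-2α-(triethylsilyloxy)-4αH-germacra-5,11(13)-dien-12-oate (not isolated) | C=C(C(=O)[O-])[C@H]1/C=C\[C@@H](COCc2ccc(OC)cc2)C[C@H](O[Si](CC)(CC)CC)[C@H]3O[C@]3(C)C[C@@H]1O.[Li+] | intermediate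
28 | 1β,10α-epoxy-8α-hydroxy-5β-iodo-15-[(4-methoxybenzyl)oxy]-2α-(triethylsilyloxy)-4αH-germacr-11(13)-en-12,6α-olide | C=C1C(=O)O[C@@H]2[C@@H](I)[C@@H](COCc3ccc(OC)cc3)C[C@H](O[Si](CC)(CC)CC)[C@H]4O[C@]4(C)C[C@H](O)[C@@H]12 | intermediate
29 | 1β,10α-epoxy-8α-hydroxy-15-[(4-methoxybenzyl)oxy]-2α-(triethylsilyloxy)-4αH-germacr-11(13)-en-12,6α-olide | C=C1C(=O)O[C@@H]2C[C@@H](COCc3ccc(OC)cc3)C[C@H](O[Si](CC)(CC)CC)[C@H]4O[C@]4(C)C[C@H](O)[C@@H]12 | intermediate
30 | 1β,10α-epoxy-15-[(4-methoxybenzyl)oxy]-8α-(tigloyloxy)-2α-(triethylsilyloxy)-4αH-germacr-11(13)-en-12,6α-olide | C=C1C(=O)O[C@@H]2C[C@@H](COCc3ccc(OC)cc3)C[C@H](O[Si](CC)(CC)CC)[C@H]4O[C@]4(C)C[C@H](OC(=O)/C(C)=C/C)[C@@H]12 | intermediate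
31 | 1β,10α-epoxy-15-hydroxy-8α-(tigloyloxy)-2α-(triethylsilyloxy)-4αH-germacr-11(13)-en-12,6α-olide | C=C1C(=O)O[C@@H]2C[C@@H](CO)C[C@H](O[Si](CC)(CC)CC)[C@H]3O[C@]3(C)C[C@H](OC(=O)/C(C)=C/C)[C@@H]12 | intermediate
32 | 1β,10α-epoxy-15-oxo-8α-(tigloyloxy)-2α-(triethylsilyloxy)-4αH-germacr-11(13)-en-12,6α-olide | C=C1C(=O)O[C@@H]2C[C@@H](C=O)C[C@H](O[Si](CC)(CC)CC)[C@H]3O[C@]3(C)C[C@H](OC(=O)/C(C)=C/C)[C@@H]12 | intermediate
33 | 1β,10α-epoxy-2α-hydroxy-15-oxo-8α-(tigloyloxy)-4αH-germacr-11(13)-en-12,6α-olide | C=C1C(=O)O[C@@H]2C[C@@H](C=O)C[C@H](O)[C@H]3O[C@]3(C)C[C@H](OC(=O)/C(C)=C/C)[C@@H]12 | target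

**Count and risks**

Total step count: 24. Longest linear sequence: 19 steps (steps 1–7, then 13–24).

Steps most likely to fail:

Step 18 (ring-closing metathesis). Intermolecular metathesis to oligomers, formation of the E olefin, or no turnover may result, because both allylic positions are branched and the ring must close onto a trans-fused lactone. Fallback: the temporary lactone is opened before ring closure so that a freer monocyclic ring is formed. From 25, LiOH in THF/H2O followed by evaporation and MeI in DMF gives the methyl ester of the ring-opened hydroxy acid F1. Metathesis of F1 with the same catalyst gives the monocyclic (5Z)-cyclodecene hydroxy ester F2. The conditions of step 19 (LiOH, then I2/NaHCO3) convert F2 directly into 28, where the route is rejoined.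

Step 19 (iodolactonisation). Poor discrimination between trans and cis ring fusion, capture of the iodonium ion by the epoxide oxygen or the C8 hydroxyl, or 6-endo closure may occur. Fallback: the kinetic halonium capture is replaced by a reversible selenium-mediated cyclisation under thermodynamic control. From 26, LiOH and then PhSeCl (THF, −78 °C to rt) should give the 5β-phenylselanyl 6,12-lactone F3, since seleniranium formation and ring closure are reversible and the more stable trans-fused lactone should accumulate. Bu3SnH with AIBN in toluene at 80 °C then removes selenium and gives 29.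

Step 20 (radical deiodination). Addition of the C5 radical or of the tin radical to the α-methylene lactone may give oligomers or hydrostannation. Fallback: the acrylate is masked before the reduction. From 28, Me2NH in THF at 0 °C adds to C13 to give the dimethylamino adduct F4. Bu3SnH/Et3B then gives the iodine-free amine F5. MeI gives the ammonium iodide F6 (not isolated), and NaHCO3 eliminates trimethylamine to return 29.

**Further compounds**
F1 | step 18 | methyl ester of the ring-opened hydroxy acid of 25 (C8 hydroxyl free, C12 as CO2Me) | C=C(C(=O)OC)[C@@H](C=C)[C@@H](O)C[C@@]2(C)O[C@@H]2[C@@H](O[Si](CC)(CC)CC)C[C@H](COCc3ccc(OC)cc3)C=C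
F2 | step 18 | methyl (5Z)-1β,10α-epoxy-8α-hydroxy-15-[(4-methoxybenzyl)oxy]-2α-(triethylsilyloxy)-4αH-germacra-5,11(13)-dien-12-oate | C=C(C(=O)OC)[C@H]1/C=C\[C@@H](COCc2ccc(OC)cc2)C[C@H](O[Si](CC)(CC)CC)[C@H]3O[C@]3(C)C[C@@H]1O
F3 | step 19 | 1β,10α-epoxy-8α-hydroxy-15-[(4-methoxybenzyl)oxy]-5β-(phenylselanyl)-2α-(triethylsilyloxy)-4αH-germacr-11(13)-en-12,6α-olide | C=C1C(=O)O[C@@H]2[C@@H]([Se]c3ccccc3)[C@@H](COCc4ccc(OC)cc4)C[C@H](O[Si](CC)(CC)CC)[C@H]5O[C@]5(C)C[C@H](O)[C@@H]12
F4 | step 20 | 13-(dimethylamino)-11,13-dihydro derivative of 28 (C11 epimers) | CN(C)CC1C(=O)O[C@@H]2[C@@H](I)[C@@H](COCc3ccc(OC)cc3)C[C@H](O[Si](CC)(CC)CC)[C@H]4O[C@]4(C)C[C@H](O)[C@@H]12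
F5 | step 20 | 13-(dimethylamino)-11,13-dihydro derivative of 29 (C11 epimers) | CN(C)CC1C(=O)O[C@@H]2C[C@@H](COCc3ccc(OC)cc3)C[C@H](O[Si](CC)(CC)CC)[C@H]4O[C@]4(C)C[C@H](O)[C@@H]12
F6 | step 20 | trimethylammonium iodide of F5 (not isolated) | C[N+](C)(C)CC1C(=O)O[C@@H]2C[C@@H](COCc3ccc(OC)cc3)C[C@H](O[Si](CC)(CC)CC)[C@H]4O[C@]4(C)C[C@H](O)[C@@H]12.[I-]
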